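**Retrosynthetic overview**
- The quinone comes from Ag2O oxidation of a 2-allylhydroquinone, made by Friedel–Crafts allylation of hydroquinone with a C20 (2E,6E)-allylic alcohol.
- The allylic alcohol comes from Zr-catalysed methylalumination/hydroxymethylation of a terminal enyne, which sets the 2E alkene.
- Key step: the C5–C6 bond of the nonadienyl chain is made by nickel-catalysed decarboxylative radical alkenylation. A but-3-ynyl radical from the N-hydroxyphthalimide ester of pent-4-ynoic acid couples with the E-alkenylzinc obtained by methylalumination of a ring-bearing terminal alkyne, which sets the 6E alkene.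
- The ring alkyne comes from radical hydrodecarboxylation of the Ireland–Claisen acid of an (S)-allylic pent-4-ynoate; the [3,3] shift transfers the carbinol chirality to the (R) ring carbon.
- The (S)-allylic alcohol comes from CBS reduction of 2,4,4-trimethylcyclohexenone, made by annulation of isobutyraldehyde with ethyl vinyl ketone. Ring order: the carbocycle (ring A) is built first; the quinone ring is bought as hydroquinone and only oxidised in the last step.

**Step 1**
Reactants: 1 2-methylpropanal; 2 pent-1-en-3-one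
Product: 4 2,4,4-trimethylcyclohex-2-en-1-one, via Michael adduct 2,2-dimethyl-5-oxoheptanal 3 (not isolated)
Conditions: H2SO4 (cat.), PhMe, reflux, Dean–Stark
Reagents that add atoms: none
Why: Acid-catalysed Michael addition gives keto-aldehyde 3, whose only six-ring-forming intramolecular aldol condensation (Robinson-type annulation) closes ring A with the gem-dimethyl carbon and the α-methyl enone in place; no stereocentre is formed.

**Step 2**
Reactants: 4 2,4,4-trimethylcyclohex-2-en-1-one
Product: 5 (1S)-2,4,4-trimethylcyclohex-2-en-1-ol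
Conditions: (R)-2-methyl-CBS-oxazaborolidine [(R)-1-methyl-3,3-diphenyltetrahydro-1H,3H-pyrrolo[1,2-c][1,3,2]oxazaborole] (10 mol%), BH3·SMe2, THF, −20 °C; MeOH, aq. work-up
Reagents that add atoms: none
Why: Corey–Bakshi–Shibata reduction, in which the (R)-catalyst treats the methyl-bearing alkenyl arm as the large group and delivers hydride to one carbonyl face to set the (S)-carbinol, the only source of chirality in the route.

**Step 3**
Reactants: 5 (1S)-2,4,4-trimethylcyclohex-2-en-1-ol; 6 pent-4-ynoic acid
Product: 7 (1S)-2,4,4-trimethylcyclohex-2-en-1-yl pent-4-ynoate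
Conditions: DCC, DMAP (cat.), CH2Cl2, 0 °C → rt
Reagents that add atoms: none
Why: Steglich esterification of a secondary allylic alcohol under neutral conditions, so there is no allylic transposition and the carbinol centre is untouched.

**Step 4**
Reactants: 7 (1S)-2,4,4-trimethylcyclohex-2-en-1-yl pent-4-ynoate
Product: 10 2-[(1R)-2,6,6-trimethylcyclohex-2-en-1-yl]-5-(trimethylsilyl)pent-4-ynoic acid (mixture of C2 epimers), via bis-silyl ketene acetal 8 (not isolated), via trimethylsilyl ester 9 (not isolated)
Conditions: LiN(i-Pr)2 (2.3 equiv), Me3SiCl (3 equiv), THF, −78 → 65 °C; 1 M HCl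
Reagents that add atoms: chlorotrimethylsilane, C[Si](C)(C)Cl
Why: Ireland–Claisen rearrangement, in which ketene acetal 8 rearranges suprafacially so the new C–C bond forms on the face that carried the C–O bond, giving the (R) ring stereocentre next to the gem-dimethyl carbon and moving the alkene to the 2,3-position, while the second equivalent of base and silyl chloride caps the alkyne C–H (the α-epimers are inconsequential).

**Step 5**
Reactants: 10 2-[(1R)-2,6,6-trimethylcyclohex-2-en-1-yl]-5-(trimethylsilyl)pent-4-ynoic acid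
Product: 12 (6R)-6-(but-3-yn-1-yl)-1,5,5-trimethylcyclohex-1-ene, via silylalkyne 11 (not isolated)
Conditions: 9-mesityl-10-phenylacridinium tetrafluoroborate (5 mol%), (PhS)2 (10 mol%), i-Pr2NEt (20 mol%), CF3CH2OH, 450 nm LEDs, rt; then K2CO3, MeOH, rt
Reagents that add atoms: none
Why: Photoredox hydrodecarboxylation, in which the excited acridinium oxidises the carboxylate, CO2 is lost and the secondary radical takes hydrogen from PhSH faster than it can rearrange, erasing the α-centre without touching the ring stereocentre, after which K2CO3/MeOH removes the alkynyl silane.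

**Step 6**
Reactants: 12 (6R)-6-(but-3-yn-1-yl)-1,5,5-trimethylcyclohex-1-ene; 6 pent-4-ynoic acid
Product: 16 (6R)-1,5,5-trimethyl-6-[(3E)-3-methyloct-3-en-7-yn-1-yl]cyclohex-1-ene, via E-alkenylalane 13 (not isolated), via E-alkenylzinc chloride 14 (not isolated), via N-hydroxyphthalimide ester 15 (not isolated)
Conditions: AlMe3, Cp2ZrCl2 (25 mol%), CH2Cl2, 0 °C → rt; evaporate; ZnCl2, THF, 0 °C; then 15 [second flask: 6, N-hydroxyphthalimide, DIC, DMAP (cat.), CH2Cl2, rt], Ni(acac)2 (10 mol%), 2,2'-bipyridine (10 mol%), THF/DMF, rt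
Reagents that add atoms: trimethylaluminium, C[Al](C)C
Why: Proposed new method: Zr-catalysed Negishi methylalumination adds Me–Al syn across the terminal alkyne (13), ZnCl2 moves the alkenyl group to zinc (14), and the low-valent alkenylnickel–bipyridine species reduces redox-active ester 15 by single-electron transfer so that the but-3-ynyl radical (after loss of CO2 and phthalimide anion) is captured at nickel and reductive elimination forms the C(sp3)–C(sp2) bond with retention of the E geometry; the closest known reactions are the nickel-catalysed decarboxylative alkenylation of N-hydroxyphthalimide esters with alkenylzinc reagents and the Pd-catalysed coupling of carboalumination-derived alkenylalanes in the presence of ZnCl2.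

**Step 7**
Reactants: 16 (6R)-1,5,5-trimethyl-6-[(3E)-3-methyloct-3-en-7-yn-1-yl]cyclohex-1-ene
Product: 18 (2E,6E)-3,7-dimethyl-9-[(1R)-2,6,6-trimethylcyclohex-2-en-1-yl]nona-2,6-dien-1-ol, via dienylalane 17 (not isolated)
Conditions: AlMe3, Cp2ZrCl2 (25 mol%), CH2Cl2, 0 °C → rt; evaporate; n-BuLi, THF, −78 °C; (CH2O)n, → rt; 1 M HCl
Reagents that add atoms: trimethylaluminium, C[Al](C)C; paraformaldehyde (formaldehyde source), C=O
Why: Negishi methylalumination/hydroxymethylation, in which syn addition of Me–Al to the terminal alkyne fixes the second E-trisubstituted alkene and the butyl ate complex of alane 17 adds to formaldehyde, leaving the existing alkenes and the stereocentre untouched.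

**Step 8**
Reactants: 18 (2E,6E)-3,7-dimethyl-9-[(1R)-2,6,6-trimethylcyclohex-2-en-1-yl]nona-2,6-dien-1-ol; 19 hydroquinone
Product: 21 2-{(2E,6E)-3,7-dimethyl-9-[(1R)-2,6,6-trimethylcyclohex-2-en-1-yl]nona-2,6-dien-1-yl}cyclohexa-2,5-diene-1,4-dione, via allylhydroquinone 20 (not isolated)
Conditions: 19 (5 equiv), BF3·OEt2 (30 mol%), 1,4-dioxane, rt; aqueous wash; then Ag2O, MgSO4, Et2O, rt
Reagents that add atoms: none
Why: Friedel–Crafts allylation of hydroquinone at the primary terminus of the allyl cation (all four ring positions are equivalent and excess 19 suppresses dialkylation) followed by Ag2O oxidation of the electron-rich hydroquinone 20 to the quinone, with no new stereocentre; the E-alkenes are expected to be largely retained under these mild conditions.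

**Compound list**
1 | 2-methylpropanal (isobutyraldehyde) | CC(C)C=O | starting material
2 | pent-1-en-3-one (ethyl vinyl ketone) | CCC(=O)C=C | starting material
3 | 2,2-dimethyl-5-oxoheptanal | CCC(=O)CCC(C)(C)C=O | intermediate
4 | 2,4,4-trimethylcyclohex-2-en-1-one | CC1=CC(C)(C)CCC1=O | intermediate
5 | (1S)-2,4,4-trimethylcyclohex-2-en-1-ol | CC1=CC(C)(C)CC[C@@H]1O | intermediate
6 | pent-4-ynoic acid | C#CCCC(=O)O | starting material
7 | (1S)-2,4,4-trimethylcyclohex-2-en-1-yl pent-4-ynoate | C#CCCC(=O)O[C@H]1CCC(C)(C)C=C1C | intermediate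
8 | trimethylsilyl ketene acetal of 7 carrying a C-trimethylsilyl alkyne (enol ether geometry not defined) | C[Si](C)(C)C#CCC=C(O[Si](C)(C)C)O[C@H]1CCC(C)(C)C=C1C | intermediate
9 | trimethylsilyl 2-[(1R)-2,6,6-trimethylcyclohex-2-en-1-yl]-5-(trimethylsilyl)pent-4-ynoate (C2 epimers) | C[Si](C)(C)C#CCC(C(=O)O[Si](C)(C)C)[C@H]1C(C)=CCCC1(C)C | intermediate
10 | 2-[(1R)-2,6,6-trimethylcyclohex-2-en-1-yl]-5-(trimethylsilyl)pent-4-ynoic acid (C2 epimers) | C[Si](C)(C)C#CCC(C(=O)O)[C@H]1C(C)=CCCC1(C)C | intermediate
11 | trimethyl{4-[(1R)-2,6,6-trimethylcyclohex-2-en-1-yl]but-1-yn-1-yl}silane | C[Si](C)(C)C#CCC[C@H]1C(C)=CCCC1(C)C | intermediate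
12 | (6R)-6-(but-3-yn-1-yl)-1,5,5-trimethylcyclohex-1-ene | C#CCC[C@H]1C(C)=CCCC1(C)C | intermediate
13 | dimethyl{(1E)-2-methyl-4-[(1R)-2,6,6-trimethylcyclohex-2-en-1-yl]but-1-en-1-yl}alumane | C[Al](C)/C=C(\C)CC[C@H]1C(C)=CCCC1(C)C | intermediate
14 | chloro{(1E)-2-methyl-4-[(1R)-2,6,6-trimethylcyclohex-2-en-1-yl]but-1-en-1-yl}zinc | Cl[Zn]/C=C(\C)CC[C@H]1C(C)=CCCC1(C)C | intermediate
15 | 1,3-dioxoisoindolin-2-yl pent-4-ynoate | C#CCCC(=O)ON1C(=O)c2ccccc2C1=O | intermediate
16 | (6R)-1,5,5-trimethyl-6-[(3E)-3-methyloct-3-en-7-yn-1-yl]cyclohex-1-ene | C#CCC/C=C(\C)CC[C@H]1C(C)=CCCC1(C)C | intermediate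
17 | {(1E,5E)-2,6-dimethyl-8-[(1R)-2,6,6-trimethylcyclohex-2-en-1-yl]octa-1,5-dien-1-yl}dimethylalumane | C[Al](C)/C=C(\C)CC/C=C(\C)CC[C@H]1C(C)=CCCC1(C)C | intermediate
18 | (2E,6E)-3,7-dimethyl-9-[(1R)-2,6,6-trimethylcyclohex-2-en-1-yl]nona-2,6-dien-1-ol | OC/C=C(\C)CC/C=C(\C)CC[C@H]1C(C)=CCCC1(C)C | intermediate
19 | hydroquinone (benzene-1,4-diol) | Oc1ccc(O)cc1 | starting material
20 | 2-{(2E,6E)-3,7-dimethyl-9-[(1R)-2,6,6-trimethylcyclohex-2-en-1-yl]nona-2,6-dien-1-yl}benzene-1,4-diol | Oc1ccc(O)c(C/C=C(\C)CC/C=C(\C)CC[C@H]2C(C)=CCCC2(C)C)c1 | intermediate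
21 | 2-{(2E,6E)-3,7-dimethyl-9-[(1R)-2,6,6-trimethylcyclohex-2-en-1-yl]nona-2,6-dien-1-yl}cyclohexa-2,5-diene-1,4-dione | CC1=CCCC(C)(C)[C@H]1CC/C(C)=C/CC/C(C)=C/CC1=CC(=O)C=CC1=O | target

**Step count and risks**
Total step count: 8. Longest linear sequence: 8 (steps 1 to 8; pent-4-ynoic acid and hydroquinone enter as bought).

Most likely to fail, first: step 6. The alkenyl group must move cleanly from aluminium to zinc in the presence of Al–Me groups. The free alkyne C–H of the ester and product must survive the organometallic and low-valent nickel. Methyl transfer would consume 15. The fallback sets out from 12 and uses no organozinc or organoaluminium in the coupling: methylalumination (AlMe3, Cp2ZrCl2) quenched with I2 gives the isolated vinyl iodide (6R)-6-[(3E)-4-iodo-3-methylbut-3-en-1-yl]-1,5,5-trimethylcyclohex-1-ene F1. F1 is then joined to 4-bromobut-1-yne by a reductive cross-electrophile coupling (NiBr2·glyme, 4,4'-di-tert-butyl-2,2'-bipyridine, Mn powder, NaI, DMA), in which the butynyl radical comes from the bromide. It comes back to the route at 16.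

Second: step 5. The excited acridinium can also oxidise the trisubstituted ring alkene, and the thiyl radical can add to any alkyne that loses its silyl cap early. The fallback sets out from 5 and avoids putting a carboxyl group on that carbon at all, which also bypasses the dianion chemistry of step 4. Johnson orthoester Claisen rearrangement with trimethyl orthoacetate (EtCO2H cat., 140 °C) gives methyl 2-[(1R)-2,6,6-trimethylcyclohex-2-en-1-yl]acetate F2 with the same suprafacial chirality transfer. LiAlH4 reduction gives 2-[(1R)-2,6,6-trimethylcyclohex-2-en-1-yl]ethan-1-ol F3. I2/PPh3/imidazole gives (6R)-6-(2-iodoethyl)-1,5,5-trimethylcyclohex-1-ene F4. Displacement with LiC≡CH·H2NCH2CH2NH2 in DMSO comes back to the route at 12, at the cost of one extra step.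

Third: step 8. The Lewis acid can give low yield, chroman formation, partial E/Z erosion at the 2,3-alkene, or migration of the ring alkene. The fallback sets out from 18 and replaces the cationic alkylation by a low-temperature allylstannane–quinone coupling. PBr3 (Et2O, 0 °C) gives (6R)-6-[(3E,7E)-9-bromo-3,7-dimethylnona-3,7-dien-1-yl]-1,5,5-trimethylcyclohex-1-ene F5. Bu3SnLi (THF, −78 °C) gives tributyl{(2E,6E)-3,7-dimethyl-9-[(1R)-2,6,6-trimethylcyclohex-2-en-1-yl]nona-2,6-dien-1-yl}stannane F6. BF3·OEt2-promoted addition of F6 to 1,4-benzoquinone (CH2Cl2, −78 °C, KF work-up) gives the allylhydroquinone and comes back to the route at 20, which is oxidised with Ag2O as in step 8.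

**Further compounds**
F1 | step 6 | (6R)-6-[(3E)-4-iodo-3-methylbut-3-en-1-yl]-1,5,5-trimethylcyclohex-1-ene | I/C=C(\C)CC[C@H]1C(C)=CCCC1(C)C
F2 | step 5 | methyl 2-[(1R)-2,6,6-trimethylcyclohex-2-en-1-yl]acetate | COC(=O)C[C@H]1C(C)=CCCC1(C)C
F3 | step 5 | 2-[(1R)-2,6,6-trimethylcyclohex-2-en-1-yl]ethan-1-ol | OCC[C@H]1C(C)=CCCC1(C)C
F4 | step 5 | (6R)-6-(2-iodoethyl)-1,5,5-trimethylcyclohex-1-ene | ICC[C@H]1C(C)=CCCC1(C)C
F5 | step 8 | (6R)-6-[(3E,7E)-9-bromo-3,7-dimethylnona-3,7-dien-1-yl]-1,5,5-trimethylcyclohex-1-ene | BrC/C=C(\C)CC/C=C(\C)CC[C@H]1C(C)=CCCC1(C)C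
F6 | step 8 | tributyl{(2E,6E)-3,7-dimethyl-9-[(1R)-2,6,6-trimethylcyclohex-2-en-1-yl]nona-2,6-dien-1-yl}stannane | CCCC[Sn](CCCC)(CCCC)C/C=C(\C)CC/C=C(\C)CC[C@H]1C(C)=CCCC1(C)C
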